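**Retrosynthetic overview**
1. Target 17 ⇐ alcohol 16 ⇐ silyl ether 15 (end-game acetylation and desilylation); the 2-methoxy-4-pyranone 15 ⇐ regioselective O-methylation of 4-hydroxy-2-pyranone 13.
2. The only ring (the pyranone) is closed late, by lactonisation of the acyclic 3,5-dioxo ester 12 to 13.
3. 12 ⇐ aldol adduct 11 ⇐ aldehyde 7 (fragment A) + keto ester 9 (fragment B): the key C–C bond (future ring C5–C6 junction to the chain carbon) is made by a β-keto ester dianion aldol.
4. 7 ⇐ alkene 5 ⇐ alcohol 4 ⇐ 10-bromodec-1-ene 1 + (S)-2-methyloxirane 2 (the stereocentre comes from the epoxide); 9 ⇐ methyl 3-oxopentanoate 8 + iodoethane.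

Assumption: the stereocentre in the given SMILES is read as (S); 1, 2 and 8 are taken as purchasable.

**Route**

Step 1
Reactants: 1 10-bromodec-1-ene; 2 (S)-2-methyloxirane
Product: 4 (2S)-tridec-12-en-2-ol, via dec-9-enylmagnesium bromide 3 (not isolated)
Conditions: Mg, THF, 40 °C; then CuI (10 mol %), 2, −30 → 0 °C; aq NH4Cl
Reagents that add atoms: none
Why: Grignard formation followed by copper-catalysed SN2 epoxide opening at the unhindered CH2 terminus, so the C–O stereocentre of 2 is never touched and its (S) configuration becomes the (S)-carbinol of 4.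

Step 2
Reactants: 4 (2S)-tridec-12-en-2-ol
Product: 5 tert-butyl(diphenyl)[(2S)-tridec-12-en-2-yloxy]silane
Conditions: TBDPSCl, imidazole, DMF, rt
Reagents that add atoms: tert-butyl(chloro)diphenylsilane, CC(C)(C)[Si](Cl)(c1ccccc1)c1ccccc1
Why: Imidazole-promoted silyl ether formation at oxygen leaves the stereocentre unchanged and installs a group that tolerates the dianion, DBU and the acidic methylation step.

Step 3
Reactants: 5 tert-butyl(diphenyl)[(2S)-tridec-12-en-2-yloxy]silane
Product: 7 (11S)-11-[(tert-butyldiphenylsilyl)oxy]dodecanal, via secondary ozonide 6 (not isolated)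
Conditions: O3, CH2Cl2, −78 °C; then PPh3, −78 °C → rt
Reagents that add atoms: ozone, [O-][O+]=O
Why: Ozonolysis (Criegee mechanism) with reductive work-up cleaves the only alkene cleanly to the aldehyde; the ozonide carbon stereocentre is uncontrolled and is destroyed on reduction.

Step 4
Reactants: 8 methyl 3-oxopentanoate
Product: 9 methyl 2-ethyl-3-oxopentanoate (racemic)
Conditions: EtI (1.2 equiv), K2CO3, acetone, reflux
Reagents that add atoms: iodoethane, CCI
Why: C-alkylation of the stabilised β-keto ester enolate (acetoacetic ester alkylation) with a primary iodide; the new C2 centre is racemic and later becomes sp2.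

Step 5
Reactants: 9 methyl 2-ethyl-3-oxopentanoate (1.5 equiv); 7 (11S)-11-[(tert-butyldiphenylsilyl)oxy]dodecanal
Product: 11 methyl (15S)-15-[(tert-butyldiphenylsilyl)oxy]-2-ethyl-5-hydroxy-4-methyl-3-oxohexadecanoate (mixture of diastereomers at C2/C4/C5), via sodium lithium dianion 10 (not isolated)
Conditions: NaH, THF, 0 °C; n-BuLi, 0 °C; then 7, −78 °C; aq NH4Cl
Reagents that add atoms: none
Why: Key step, a Huckin–Weiler dianion aldol addition in which the more reactive γ-carbanion adds to the aldehyde at −78 °C; the three new centres form as a mixture that does not matter because all become sp2 in steps 6 and 7, while C15 is remote and untouched.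

Step 6
Reactants: 11 methyl (15S)-15-[(tert-butyldiphenylsilyl)oxy]-2-ethyl-5-hydroxy-4-methyl-3-oxohexadecanoate
Product: 12 methyl (15S)-15-[(tert-butyldiphenylsilyl)oxy]-2-ethyl-4-methyl-3,5-dioxohexadecanoate
Conditions: Dess–Martin periodinane, CH2Cl2, 0 °C → rt
Reagents that add atoms: none
Why: Dess–Martin oxidation converts the secondary β-hydroxy ketone to the 1,3-diketone under mild conditions without retro-aldol cleavage, and removes the C5 stereocentre.

Step 7
Reactants: 12 methyl (15S)-15-[(tert-butyldiphenylsilyl)oxy]-2-ethyl-4-methyl-3,5-dioxohexadecanoate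
Product: 13 6-[(10S)-10-[(tert-butyldiphenylsilyl)oxy]undecyl]-3-ethyl-4-hydroxy-5-methyl-2H-pyran-2-one
Conditions: DBU (1,8-diazabicyclo[5.4.0]undec-7-ene), toluene, 60 °C; then 1 M aq HCl
Reagents that add atoms: none
Why: Base-mediated lactonisation (intramolecular O-acylation of the δ-enolate by the methyl ester, with loss of methanol) gives the aromatic-like 4-hydroxy-2-pyranone, erasing the C2 and C4 centres.

Step 8
Reactants: 13 6-[(10S)-10-[(tert-butyldiphenylsilyl)oxy]undecyl]-3-ethyl-4-hydroxy-5-methyl-2H-pyran-2-one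
Product: 15 2-[(10S)-10-[(tert-butyldiphenylsilyl)oxy]undecyl]-5-ethyl-6-methoxy-3-methyl-4H-pyran-4-one, via pyrylium triflate 14 (not isolated)
Conditions: MeOTf, CH2Cl2, 0 °C → rt; then aq NaHCO3
Reagents that add atoms: methyl trifluoromethanesulfonate, COS(=O)(=O)C(F)(F)F
Why: Regioselective O-methylation of the neutral hydroxypyranone by a hard methylating agent occurs at the ring carbonyl oxygen (a vinylogous carbonate), and deprotonation of the resulting 4-hydroxy-2-methoxypyrylium salt gives the 2-methoxy-4-pyranone.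

Step 9
Reactants: 15 2-[(10S)-10-[(tert-butyldiphenylsilyl)oxy]undecyl]-5-ethyl-6-methoxy-3-methyl-4H-pyran-4-one
Product: 16 5-ethyl-2-[(10S)-10-hydroxyundecyl]-6-methoxy-3-methyl-4H-pyran-4-one
Conditions: Bu4NF/AcOH (1:1), THF, rt → 45 °C
Reagents that add atoms: none
Why: Fluoride-mediated desilylation driven by the strong Si–F bond, buffered with acetic acid to protect the methoxypyranone from basic fluoride, cleaves only the Si–O bond so the (S) centre is retained.

Step 10
Reactants: 16 5-ethyl-2-[(10S)-10-hydroxyundecyl]-6-methoxy-3-methyl-4H-pyran-4-one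
Product: 17 (2S)-11-(5-ethyl-6-methoxy-3-methyl-4-oxo-4H-pyran-2-yl)undecan-2-yl acetate
Conditions: Ac2O, pyridine, 4-(dimethylamino)pyridine (cat.), CH2Cl2, rt
Reagents that add atoms: acetic anhydride, CC(=O)OC(C)=O
Why: Nucleophile-catalysed O-acylation of the secondary alcohol forms the acetate without breaking the C–O bond, so the (S) configuration is retained.

**Compound list**
1 | 10-bromodec-1-ene | C=CCCCCCCCCBr | starting material
2 | (S)-2-methyloxirane [(S)-propylene oxide] | C[C@H]1CO1 | starting material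
3 | dec-9-enylmagnesium bromide (formed in situ) | C=CCCCCCCCC[Mg]Br | intermediate
4 | (2S)-tridec-12-en-2-ol | C=CCCCCCCCCC[C@H](C)O | intermediate
5 | tert-butyl(diphenyl)[(2S)-tridec-12-en-2-yloxy]silane | C=CCCCCCCCCC[C@H](C)O[Si](c1ccccc1)(c1ccccc1)C(C)(C)C | intermediate
6 | 3-[(10S)-10-[(tert-butyldiphenylsilyl)oxy]undecyl]-1,2,4-trioxolane (secondary ozonide, formed in situ, ring carbon unassigned) | O1OC(CCCCCCCCC[C@H](C)O[Si](c2ccccc2)(c2ccccc2)C(C)(C)C)OC1 | intermediate
7 | (11S)-11-[(tert-butyldiphenylsilyl)oxy]dodecanal | O=CCCCCCCCCC[C@H](C)O[Si](c1ccccc1)(c1ccccc1)C(C)(C)C | intermediate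
8 | methyl 3-oxopentanoate | CCC(=O)CC(=O)OC | starting material
9 | methyl 2-ethyl-3-oxopentanoate (racemic) | CCC(=O)C(CC)C(=O)OC | intermediate
10 | sodium lithium dianion of methyl 2-ethyl-3-oxopentanoate (formed in situ) | [Na+].[Li+].CC=C([O-])C(CC)=C([O-])OC | intermediate
11 | methyl (15S)-15-[(tert-butyldiphenylsilyl)oxy]-2-ethyl-5-hydroxy-4-methyl-3-oxohexadecanoate (diastereomer mixture at C2/C4/C5) | COC(=O)C(CC)C(=O)C(C)C(O)CCCCCCCCC[C@H](C)O[Si](c1ccccc1)(c1ccccc1)C(C)(C)C | intermediate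
12 | methyl (15S)-15-[(tert-butyldiphenylsilyl)oxy]-2-ethyl-4-methyl-3,5-dioxohexadecanoate | COC(=O)C(CC)C(=O)C(C)C(=O)CCCCCCCCC[C@H](C)O[Si](c1ccccc1)(c1ccccc1)C(C)(C)C | intermediate
13 | 6-[(10S)-10-[(tert-butyldiphenylsilyl)oxy]undecyl]-3-ethyl-4-hydroxy-5-methyl-2H-pyran-2-one | CCc1c(O)c(C)c(CCCCCCCCC[C@H](C)O[Si](c2ccccc2)(c2ccccc2)C(C)(C)C)oc1=O | intermediate
14 | 2-[(10S)-10-[(tert-butyldiphenylsilyl)oxy]undecyl]-5-ethyl-4-hydroxy-6-methoxy-3-methylpyrylium trifluoromethanesulfonate (formed in situ) | CCc1c(OC)[o+]c(CCCCCCCCC[C@H](C)O[Si](c2ccccc2)(c2ccccc2)C(C)(C)C)c(C)c1O.[O-]S(=O)(=O)C(F)(F)F | intermediate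
15 | 2-[(10S)-10-[(tert-butyldiphenylsilyl)oxy]undecyl]-5-ethyl-6-methoxy-3-methyl-4H-pyran-4-one | CCc1c(OC)oc(CCCCCCCCC[C@H](C)O[Si](c2ccccc2)(c2ccccc2)C(C)(C)C)c(C)c1=O | intermediate
16 | 5-ethyl-2-[(10S)-10-hydroxyundecyl]-6-methoxy-3-methyl-4H-pyran-4-one | CCc1c(OC)oc(CCCCCCCCC[C@H](C)O)c(C)c1=O | intermediate
17 | (2S)-11-(5-ethyl-6-methoxy-3-methyl-4-oxo-4H-pyran-2-yl)undecan-2-yl acetate | CCc1c(OC)oc(CCCCCCCCC[C@H](C)OC(C)=O)c(C)c1=O | target

**Totals**
Total step count: 10. Longest linear sequence: 9 steps (steps 1, 2, 3, 5, 6, 7, 8, 9, 10 from 10-bromodec-1-ene); step 4 is a one-step side branch.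

**Three steps most likely to fail, with fallbacks**

Step 5 (dianion aldol). The hindered α-ethyl dianion may form incompletely, and the enolisable aldehyde can be deprotonated or the adduct can revert by retro-aldol. The fallback sets out from aldehyde 7 and comes back at diketo ester 12, so step 6 is no longer needed. Aldehyde 7 is oxidised under Pinnick conditions (NaClO2, NaH2PO4, 2-methylbut-2-ene, t-BuOH/H2O) to (11S)-11-[(tert-butyldiphenylsilyl)oxy]dodecanoic acid F1. This is coupled with N,O-dimethylhydroxylamine hydrochloride (EDC·HCl, Et3N, CH2Cl2) to the Weinreb amide (11S)-11-[(tert-butyldiphenylsilyl)oxy]-N-methoxy-N-methyldodecanamide F2. A Claisen-type C-acylation of dianion 10 (2.5 equiv, since the product quenches one equivalent) with F2 at −78 → 0 °C then gives 12 directly. The amide cannot enolise towards a retro-reaction and its chelated tetrahedral adduct prevents over-addition.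

Step 8 (regioselective methylation). Some 4-methoxy-2-pyranone isomer may form, and the strongly acidic pyrylium triflate may damage the silyl ether. The fallback sets out from 13 and comes back at 15. Compound 13 is silylated with hexamethyldisilazane (cat. Me3SiCl, toluene, 80 °C, then evaporation) to 6-[(10S)-10-[(tert-butyldiphenylsilyl)oxy]undecyl]-3-ethyl-5-methyl-4-[(trimethylsilyl)oxy]-2H-pyran-2-one F3. With the 4-oxygen blocked, MeOTf in CH2Cl2 can alkylate only the ring carbonyl oxygen. The resulting 2-[(10S)-10-[(tert-butyldiphenylsilyl)oxy]undecyl]-5-ethyl-6-methoxy-3-methyl-4-[(trimethylsilyl)oxy]pyrylium trifluoromethanesulfonate F4 loses its trimethylsilyl group on aqueous NaHCO3 work-up to give 15, with no free triflic acid present at any point.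

Step 9 (desilylation next to the methoxypyranone). The hindered secondary TBDPS ether cleaves slowly, and fluoride or adventitious hydroxide can demethylate the vinylogous carbonate. The fallback sets out from 13 and comes back at target 17, replacing steps 8 to 10. The silyl group is removed at the hydroxypyranone stage, where the ring is an inert pyranolate (Bu4NF, THF, 45 °C), giving 3-ethyl-4-hydroxy-6-[(10S)-10-hydroxyundecyl]-5-methyl-2H-pyran-2-one F5. Exhaustive acetylation (Ac2O, pyridine, 4-(dimethylamino)pyridine) gives the diacetate (2S)-11-[4-(acetyloxy)-5-ethyl-3-methyl-6-oxo-6H-pyran-2-yl]undecan-2-yl acetate F6. Only its enol (vinylogous anhydride) acetate is cleaved by MeOH/Et3N at 0 °C, giving (2S)-11-(5-ethyl-4-hydroxy-3-methyl-6-oxo-6H-pyran-2-yl)undecan-2-yl acetate F7. MeOTf in CH2Cl2 then methylates the ring carbonyl oxygen to 2-[(10S)-10-(acetyloxy)undecyl]-5-ethyl-4-hydroxy-6-methoxy-3-methylpyrylium trifluoromethanesulfonate F8, which gives 17 on aqueous NaHCO3 work-up. The acid-stable acetate is already in place, so no fluoride ever meets the methoxypyranone.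

**Further compounds**
F1 | step 5 | (11S)-11-[(tert-butyldiphenylsilyl)oxy]dodecanoic acid | OC(=O)CCCCCCCCC[C@H](C)O[Si](c1ccccc1)(c1ccccc1)C(C)(C)C
F2 | step 5 | (11S)-11-[(tert-butyldiphenylsilyl)oxy]-N-methoxy-N-methyldodecanamide | CON(C)C(=O)CCCCCCCCC[C@H](C)O[Si](c1ccccc1)(c1ccccc1)C(C)(C)C
F3 | step 8 | 6-[(10S)-10-[(tert-butyldiphenylsilyl)oxy]undecyl]-3-ethyl-5-methyl-4-[(trimethylsilyl)oxy]-2H-pyran-2-one | CCc1c(O[Si](C)(C)C)c(C)c(CCCCCCCCC[C@H](C)O[Si](c2ccccc2)(c2ccccc2)C(C)(C)C)oc1=O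
F4 | step 8 | 2-[(10S)-10-[(tert-butyldiphenylsilyl)oxy]undecyl]-5-ethyl-6-methoxy-3-methyl-4-[(trimethylsilyl)oxy]pyrylium trifluoromethanesulfonate | CCc1c(OC)[o+]c(CCCCCCCCC[C@H](C)O[Si](c2ccccc2)(c2ccccc2)C(C)(C)C)c(C)c1O[Si](C)(C)C.[O-]S(=O)(=O)C(F)(F)F
F5 | step 9 | 3-ethyl-4-hydroxy-6-[(10S)-10-hydroxyundecyl]-5-methyl-2H-pyran-2-one | CCc1c(O)c(C)c(CCCCCCCCC[C@H](C)O)oc1=O
F6 | step 9 | (2S)-11-[4-(acetyloxy)-5-ethyl-3-methyl-6-oxo-6H-pyran-2-yl]undecan-2-yl acetate | CCc1c(OC(C)=O)c(C)c(CCCCCCCCC[C@H](C)OC(C)=O)oc1=O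
F7 | step 9 | (2S)-11-(5-ethyl-4-hydroxy-3-methyl-6-oxo-6H-pyran-2-yl)undecan-2-yl acetate | CCc1c(O)c(C)c(CCCCCCCCC[C@H](C)OC(C)=O)oc1=O
F8 | step 9 | 2-[(10S)-10-(acetyloxy)undecyl]-5-ethyl-4-hydroxy-6-methoxy-3-methylpyrylium trifluoromethanesulfonate | CCc1c(OC)[o+]c(CCCCCCCCC[C@H](C)OC(C)=O)c(C)c1O.[O-]S(=O)(=O)C(F)(F)F
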